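Target in Saturday's closed flask climbs to a plateau, and that plateau is read here as a record of what substrate did on its way out: it coupled with coupling partner through intermediate B, or it left as side product. The reckoning therefore follows the fraction of substrate left and asks how fast each exit runs at a given [coupling partner].

| flask | substrate | coupling partner | remark | time |
|---|---|---|---|---|
| Saturday's | 0.10 M | 0.30 M | run made earlier |  |
| Friday's | 0.10 M | 0.42 M | run made earlier |  |
| Thursday's | 0.10 M | 0.66 M | run made earlier |  |
| west | 0.10 M | 0.300 M | everything together in a closed stirred flask, run for 30 h | 30 h |
| north | 0.10 M | 0.300 M | a single well-mixed tank run continuously and read at steady state, 30 h in it on average |  |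
| south-west | 0.10 M | 0.300 M (fed, over 24.0 h) | a stirred flask in which coupling partner is dosed at a steady rate over 24.0 h without added volume, worked up at 30 h | 30 h |
| south-east | 0.10 M (fed, over 24.0 h) | 0.300 M | all but substrate at the start; substrate goes in evenly over 24.0 h, the run ends at 30 h | 30 h |

| run | time / h | target / % | substrate / % |
|---|---|---|---|
| Saturday's | 4.00 | 50 | 6 |
| Saturday's | 8.00 | 66 | 0 |
| Saturday's | 12.0 | 69 | 0 |
| Saturday's | 15.0 | 71 | 0 |
| Saturday's | 20.0 | 70 | 3 |
| Saturday's | 25.0 | 69 | 0 |
| Saturday's | 30.0 | 71 | 0 |
| Friday's | 1.50 | 24 | 14 |
| Friday's | 5.00 | 63 | 0 |
| Friday's | 8.00 | 69 | 0 |
| Friday's | 12.0 | 68 | 0 |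
| Friday's | 20.0 | 73 | 2 |
| Friday's | 25.0 | 72 | 0 |
| Friday's | 30.0 | 74 | 2 |
| Thursday's | 4.00 | 61 | 0 |
| Thursday's | 8.00 | 72 | 1 |
| Thursday's | 12.0 | 68 | 0 |
| Thursday's | 15.0 | 72 | 0 |
| Thursday's | 20.0 | 74 | 2 |
| Thursday's | 25.0 | 72 | 0 |
| Thursday's | 30.0 | 76 | 0 |

(readings scatter by 1.5 percentage points)

- the stated concentrations are those of everything mixed, before any reaction; amounts are the same in each set-up
- what may be going on: substrate <-> intermediate A; substrate + coupling partner -> intermediate B; substrate -> side product; intermediate B -> target; coupling partner + intermediate B <-> intermediate C
- the feed brings no volume worth counting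
- the earlier runs were made in a closed, stirred flask

* order of the set-ups by the amount of target at the outlet or at the end, in percent of the substrate put in, highest first (west / north / south-west / south-east)
* amount of target at the outlet or at the end, in percent of the substrate put in, west
* amount of target at the outlet or at the end, in percent of the substrate put in, north
* amount of target at the outlet or at the end, in percent of the substrate put in, south-west
* amount of target at the outlet or at the end, in percent of the substrate put in, south-east

Saturday's table comes first. At 4.00 h substrate reads 6%, so the two exits together take about 0.703 /h, as a reading with its scatter. At 30.0 h target reads 71%. If the rest counts as lost, forward beats loss by odds of 2.45, and the loss exit takes about 0.204 /h. The coupling exit is taken as pseudo-first-order, proportional to [coupling partner]. Saturday's run then gives 0.123 M: this is the break-even [coupling partner], the level at which the two exits run equally fast.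

Thursday's run tests it. Break-even predicts 84.3% at 0.66 M, but the reading at 30.0 h is 76%, so the figure stays a rough one.

In south-west coupling partner enters at 0.0125 M/h. Substrate's lifetime there is taken as one over both exits at the level dosed by the end of that lifetime, which reckons to 3.59 h. By then the coupling partner dosed into south-west reckons to 0.0449 M, below break-even, and the reckoned forward share, [coupling partner] over the sum of [coupling partner] and break-even, comes to 26.8%.

The forecast says west 70.5%, south-east 70%, north 62% and south-west 38% (range 20% to 58%), in the order west > south-east > north > south-west, on the ground for south-west that “substrate sits with little partner, so side reaction wins”, and for south-west it stands above the reckoning here.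

The flasks give west 71.4%, south-east 68.5%, north 62.2% and south-west 30.9%, in the order west > south-east > north > south-west.

    substrate ⇌ intermediate A (K = 0.640, k = 0.0221 /min)
    substrate + coupling partner → intermediate B (k = 0.0521 /M/min)
    substrate → side product (k = 0.00410 /min)
    intermediate B → target (k = 0.0106 /min)
    coupling partner + intermediate B ⇌ intermediate C (K = 14.0 /M, k = 0.00637 /M/min)

Target in south-west ends 4.1 percentage points above the reckoned share, with 68.2% side product beside it. Break-even then goes to a neighbour, dosed like south-west but charged with 1.2 M of coupling partner. Its substrate lifetime reckons to 2.45 h, and by then its [coupling partner] is 0.123 M, level with break-even, so half of its substrate should go forward. That neighbour ends with 50.1% target.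

(The data come from a simulation for substances that don't exist; scatter was added.)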